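J is the one I watch: on the list of suspects it is the catalyst of E + X + J → J + D, and it has to be made first, from X + L.

| flask | E | X | L | remark | time |
|---|---|---|---|---|---|
| east | 0.80 M | 1.6 M | 4.3 mM | run made earlier |  |
| north | 0.80 M | 1.6 M | 12 mM | run made earlier |  |
| north-west | 0.61 M | 1.6 M | 5 mM | run made earlier |  |
| summer | 0.50 M | 1.00 M | 8.0 mM |  | 8.0 h |
| noon | 0.40 M | 0.500 M | 5.0 mM |  | 8.0 h |
| autumn | 0.80 M | 1.60 M | 5.0 mM |  | 8.0 h |
| winter | 0.80 M | 2.50 M | 3.0 mM |  | 8.0 h |
| dusk | 0.80 M | 3.00 M | 5.0 mM |  | 8.0 h |

| run | time / h | D / % |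
|---|---|---|
| east | 0.667 | 0 |
| east | 1.33 | 0 |
| east | 3.00 | 3 |
| east | 8.00 | 20 |
| north | 2.00 | 6 |
| north | 4.00 | 16 |
| north | 6.00 | 31 |
| north | 8.00 | 43 |
| north-west | 1.00 | 0 |
| north-west | 3.00 | 4 |
| north-west | 5.00 | 9 |
| north-west | 8.00 | 22 |

(standard deviation of a reading: 1.5 percentage points)

- on the list of suspects stand: D + J <-> G + J; X + L -> J + Z; E + X + J <-> J + D

1. the flasks put in order of amount of D, in percent of the E charged, best first, at 8.0 h (summer / noon / autumn / winter / dusk)
2. the amount of D, in percent of the E charged of the flask you put first, at 8.0 h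
3. the amount of D, in percent of the E charged of the flask you put last, at 8.0 h

I reckon by hand. While [X] and [L] stay near their charges, [J] grows in step with [X][L] and time, so E falls pseudo-first-order with a rate constant that itself grows with time. Call Λ the logarithm of E charged over E left. Then Λ goes as [X] squared, times [L], times time squared, and [E] drops out.

I turn each setting in turn. From 4.00 h to 8.00 h in north, Λ should grow by a factor 4.00, and the readings give 3.22. From east to north, [L] rises by a factor 2.79, and Λ at the last reading by 2.52. For [E], I take Λ at the last reading, 8.00 h, and scale it in proportion to [L] of 5.0 mM: the readings of east, north and north-west then give 0.259, 0.234 and 0.248, close together although north-west has less E. [X] stood at 1.6 M in these runs, so its square rests on the list of suspects, not on readings.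

I carry the mean, 0.247: the build-up number κ, which is Λ at 8.0 h for [X] at 1.60 M and [L] at 5.0 mM. Dividing Λ of one flask by Λ of another at one time, time drops out, so at 8.0 h any flask has κ times the square of its [X] over 1.60 M, times its [L] over 5.0 mM, and the ranking follows [X] squared times [L]. That product is greater in dusk than in winter, in winter than in autumn, in autumn than in summer, and in summer than in noon. With κ I reckon 58.1% of D for dusk and 2.39% for noon, both at [L] of 5.0 mM.

The forecast sees a rise that “points to a catalyst J slowly built up from X + L”. It gives dusk > winter > autumn > summer > noon, with 52% for the first (42% to 62%) and 2.5% for the last (1.5% to 4%). Its dusk figure, trimmed from about 57% for losses, is lower than mine of 58.1%.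

The flasks give dusk > winter > autumn > summer > noon, with 52.1% in dusk and 2.80% in noon.

    D + J ⇌ G + J, rate k1*[J]*[D] forward; the back reaction follows from the equilibrium constant (K = 1.40, k = 1.50 L mol⁻¹ h⁻¹)
    X + L → J + Z (k = 0.0330 L mol⁻¹ h⁻¹)
    E + X + J ⇌ J + D (K = 7.80 L mol⁻¹, k = 23.0 L² mol⁻² h⁻¹)

In dusk, X + L kept making J up to 8.00 h, when L stood at 47.5% and J at 52.5% of the catalyst charged, while G had reached 0.545% of the E charged; my 58.1% lies above that flask. In noon, L was still at 87.7% and J at 12.3% while D grew, and my 2.39% lies below the flask.

For the neighbour of noon with [L] at 0.020 M, κ of 0.247 gives 9.21% of D at 8.0 h. That flask gives 10.1%, with L at 88.0%.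

The readings were generated by integration on assumed constants, and the scatter is random.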